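Skeleton numbering used throughout: C1 (methyl-bearing fusion carbon), C2 and C3 (methylenes), C4 (carbinol carbon bearing isopropyl and the ester oxygen), C5 (fusion CH), C6 (secondary carbinol), C7 (methylene), C8 (methyl-bearing epoxide carbon), C9 (epoxide CH), C10 (methylene). Ring A = C1–C5; ring B = C1, C5, C6, C7, C8, C9, C10.

## Analysis of the target

CNP0315707.1 is a daucane sesquiterpenoid ester: cyclopentane ring A is trans-fused along C1–C5 to cycloheptane ring B, and the tertiary oxygen on C4 carries a 4-hydroxy-3-methoxybenzoyl (vanilloyl) group. There are six stereocentres, C1 (R), C4 (R), C5 (S), C6 (S), C8 (R) and C9 (S). The C1 methyl and H5 are trans. The C4 oxygen lies on the face of the C1 methyl and is cis to the C5–C6 bond. The C6 hydroxyl and the epoxide oxygen both lie on the face of H5, opposite the angular methyl. The sensitive groups are the trisubstituted epoxide, the tertiary aryl ester, which has a free hydroxyl in a 1,3-relation that invites acyl migration to O6 under base, and the free phenol. A free C4 hydroxyl would also sit correctly for rear-side attack on C8 of the epoxide, so the epoxide cannot coexist with it. The difficulties are the quaternary C1 as a single enantiomer next to the contiguous C4–C5–C6 triad, acylation of the hindered tertiary oxygen while the accessible secondary hydroxyl ends up free, and a seven-membered ring with an epoxide of defined face. The strategy rests on one feature: with a carbonyl oxygen on C4, ring A is a cyclopentanone whose β-carbon is C1 and whose α-carbon is C5. The two bonds that tie ring A to ring B, C1–C10 and C5–C6, are then the bonds made when a nucleophile adds to the β-position of an enone and the resulting enolate adds to an aldehyde, and C6 receives its oxygen in the same event.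

## Retrosynthetic reasoning

**Epoxide (24 to 23).** The two C–O bonds of the oxirane at C8 and C9 are cut first, leaving the C8=C9 alkene of 23. The epoxide is the most fragile group and would survive neither low-valent metals, organometallic reagents nor aqueous acid. It must also follow acylation of O4, because a free C4 hydroxyl would open it from the rear at C8. The forward reaction has to deliver oxygen to the face of H5; the free C6 hydroxyl of 23 sits on that face and can direct a metal-bound peroxide.

**Silyl groups (23 to 22).** Both O–Si bonds, at O6 and at the phenol, are cut together. One type of protecting group for both positions means one deprotection. The forward reaction must avoid a free C6 alkoxide, which could take the acyl group over from O4.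

**Ester (22 to 16 and 20).** The acyl C–O4 bond is cut, which makes the route convergent. The acid chloride 20 comes from vanillic acid 17 through acid 19, with the doubly silylated 18 as a transient. The forward reaction is the acylation of a tertiary alkoxide, which is why 16 carries O6 as a silyl ether. The ester is attached after ring B is closed because an aryl ester would not be safe under reductive carbonyl coupling.

**Ring B (16 to 15).** The C8=C9 bond is cut to a C9 aldehyde and a C8 methyl ketone. It is the only sp2–sp2 bond of ring B, so closing there creates no stereocentre and the trans fusion is already fixed by C1 and C5. The forward reaction is a reductive coupling of the two carbonyls by low-valent titanium under dilution.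

**Masked carbonyls (15 to 13 to 12).** The C9 aldehyde is traced to the silyl-substituted C10=C9 alkene of 12 through its epoxide 13, with 14 as transient. The C8 ketone is traced to the cyclic ketal. Both carbonyls have to stay hidden while the C4 ketone is attacked, and one acid treatment frees both.

**Isopropyl group (12 to 11).** The C4–isopropyl bond is cut, which returns C4 to the ketone oxidation level that makes ring A an enone-derived cyclopentanone. The forward reaction is a 1,2-addition to a hindered, enolisable ketone from the face opposite the C5 side chain, which places the new hydroxyl cis to that chain as the target requires.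

**C6 silyl ether (11 to 10).** The O6–Si bond is cut. The silyl ether keeps the aldol from reverting under the basic organometallic reagent and later distinguishes O6 from O4.

**Key disconnection (10 to 8, 4 and 7).** C1–C10 and C5–C6 are cut together. Enone 8 accepts the alkenyl group of 4 at C1, and the enolate 9 so formed adds through C5 to aldehyde 7. Three achiral pieces give all fifteen skeletal carbons except the isopropyl group, with C1, C5 and C6 set and every later carbonyl already in place in masked form.

**Fragments.** Grignard reagent 4 comes from bromide 3, which comes from stannane 2 by tin–halogen exchange and from alkyne 1 by hydrostannation. Aldehyde 7 comes from ketal ester 6 by partial reduction and from keto ester 5 by ketalisation. Enone 8 is used as bought.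

## Alternatives that were turned down

**Alternative 1:** a divinylcyclopropane rearrangement.
- **Disconnection and key step.** C1–C10 is cut in the retro-sense of a [3,3] shift. The precursor is the cis-divinylcyclopropane A1, whose three-membered ring is C6–C7–C8 and whose two alkenes are C5=C1 of a cyclopentene and the C9=C10 vinyl group. On heating, the C6–C8 bond breaks and C1–C10 forms, giving the bicyclic silyl enol ether A2.
- **For it.** One reagent-free step closes ring B, makes the quaternary C1 and places the C8=C9 alkene, its methyl and the C6 oxygen correctly. On ring construction it is stronger than the chosen route, which needs a separate carbonyl coupling.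
- **Against it.** The terminus C1 is a fully substituted alkene carbon, so either its methyl or its ring methylene must point into the boat transition state. That raises the barrier and favours the competing homo-1,5-hydrogen shift. C1 is set only if A1 is a single cis-cyclopropane diastereomer relative to the remote C4 centre, and nothing in the structure secures that. After the rearrangement C5 is sp2, so C5 and C6 still have to be set by protonation and by ketone reduction from the hindered face of the angular methyl.
- **Comparison.** The chosen route fixes C1, C5 and C6 in one kinetically controlled step and leaves nothing to correct at the ring fusion.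

**Alternative 2:** a carbenoid C–H insertion.
- **Disconnection and key step.** C4–C5 of ring A is cut. The diazo ester A3 would give, with a dirhodium tetracarboxylate catalyst, a carbenoid at C5 that inserts into the ether-activated tertiary C4–H bond with retention, giving the cyclopentane A4.
- **For it.** The C4 oxygen stereocentre comes from an acyclic secondary carbinol and is transferred stereospecifically. On this centre it is stronger than the chosen route, which relies on facial selectivity in an organometallic addition to a crowded ketone. The tertiary oxygen is also protected from the start.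
- **Against it.** The carbenoid carbon is attached to the quaternary C1, so the diazo group must be installed at a neopentyl-type position, and a 1,2-shift of a C1 substituent competes with insertion. C1 must be made enantiopure in a separate earlier step. A4 still lacks ring B, and the closure has to form C6–C7 from an ester and an allylic ester. An allylmetal at C7 would prefer to react through C9 and give a five-membered ring, so the closure needs umpolung chemistry and several redox steps.
- **Comparison.** The chosen route makes both ring-B arms, with the right oxidation levels, in the step that sets C1.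

**Alternative 3:** a rhodium (5+2) cycloaddition.
- **Disconnection and key step.** C1–C5 and C6–C7 are cut together. The yne-vinylcyclopropane A6, built from the chiral-pool alcohol (S)-terpinen-4-ol A5 by ring cleavage, would cyclise with a monovalent rhodium carbonyl chloride catalyst to the bicyclic dienyl silyl ether A7.
- **For it.** Both rings close in one catalytic, atom-economic step, and the C4 carbinol arrives with its isopropyl group attached. On ring construction it is clearly stronger than the chosen key step, which closes no ring.
- **Against it.** A5 is sold in modest enantiomeric purity. Turning it into A6 needs ring cleavage, an aldehyde-to-alkyne conversion and a geometry-defined trisubstituted alkene. The quaternary C1 must form from a fully substituted alkene terminus, with only the distant C4 centre to control its face. A7 lacks the C8 methyl and the C6 oxygen and carries oxygen on C9, so many steps of functional-group correction follow.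
- **Comparison.** The chosen key step closes no ring, but it delivers the complete substitution pattern of ring B and three stereocentres from three simple pieces.

Key step: step 6

Assumption: the sense of induction of the copper–carbene catalyst on enone 8 is not derived here. The enantiomer of the imidazolinium salt that gives (3S)-configured 10 is settled by one trial run (both enantiomers are accessible from the two enantiomers of leucinol).

## Route

Step 1
Reactants: 1 ethynyltrimethylsilane
Product: 2 (E)-tributyl[2-(trimethylsilyl)ethenyl]stannane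
Conditions: Bu3SnH, AIBN (cat.), neat, 90 °C
Reagents that add atoms: tributyltin hydride, CCCC[SnH](CCCC)CCCC
Why: Radical hydrostannation of a terminal alkyne; the stannyl radical adds to the unsubstituted terminus and reversible radical addition should funnel the product to the E isomer.

Step 2
Reactants: 2 (E)-tributyl[2-(trimethylsilyl)ethenyl]stannane
Product: 3 (E)-(2-bromoethenyl)trimethylsilane
Conditions: Br2 (1.0 equiv), CH2Cl2, −78 °C
Reagents that add atoms: bromine, BrBr
Why: Bromodestannylation by ipso electrophilic substitution; the C–Sn bond is cleaved far faster than the C–Si bond, with retention of alkene geometry.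

Step 3
Reactants: 3 (E)-(2-bromoethenyl)trimethylsilane
Product: 4 (E)-[2-(trimethylsilyl)ethenyl]magnesium bromide
Conditions: Mg turnings (BrCH2CH2Br-activated), THF, 40 °C, concentrated solution
Reagents that add atoms: magnesium, [Mg]
Why: Grignard formation by insertion of magnesium into the alkenyl C–Br bond. The alkene geometry is of no consequence later, since both alkene carbons lose it in step 10.

Step 4
Reactants: 5 ethyl acetoacetate
Product: 6 ethyl (2-methyl-1,3-dioxolan-2-yl)acetate
Conditions: HOCH2CH2OH, p-TsOH (cat.), toluene, reflux, Dean–Stark trap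
Reagents that add atoms: ethylene glycol, OCCO
Why: Acid-catalysed ketalisation of the ketone carbonyl, driven by azeotropic removal of water; the ester is untouched.

Step 5
Reactants: 6 ethyl (2-methyl-1,3-dioxolan-2-yl)acetate
Product: 7 (2-methyl-1,3-dioxolan-2-yl)acetaldehyde
Conditions: i-Bu2AlH (DIBAL-H, 1.05 equiv), CH2Cl2, −78 °C; aq. potassium sodium tartrate
Reagents that add atoms: none
Why: Partial reduction of an ester; the tetrahedral aluminium hemiacetal, held by chelation to a dioxolane oxygen, should persist at −78 °C and release the aldehyde only on work-up.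

Step 6
Reactants: 8 3-methylcyclopent-2-en-1-one; 4 (E)-[2-(trimethylsilyl)ethenyl]magnesium bromide; 7 (2-methyl-1,3-dioxolan-2-yl)acetaldehyde
Product: 10 (2S,3S)-2-[(1S)-1-hydroxy-2-(2-methyl-1,3-dioxolan-2-yl)ethyl]-3-methyl-3-[(E)-2-(trimethylsilyl)ethenyl]cyclopentan-1-one, via bromomagnesium enolate 9 (not isolated)
Conditions: CuBr·SMe2 (5 mol %), 1-(1-hydroxy-4-methylpentan-2-yl)-3-mesityl-4,5-dihydroimidazolium hexafluorophosphate (7 mol %, the enantiomer that gives (3S)-configured 10), Et2O, −30 °C, slow addition of 4; then 7, −78 °C; aq. NH4Cl, −78 °C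
Reagents that add atoms: none
Why: The Grignard reagent 4 deprotonates the imidazolinium salt and transmetalates to monovalent copper; the carbene-bound alkenylcopper species forms a π-complex with enone 8, oxidative addition at C1 gives a trivalent copper intermediate, and reductive elimination forms C1–C10 and releases the bromomagnesium enolate 9. Enolate 9 is regiodefined (oxygen on C4, nucleophilic carbon C5) and adds to aldehyde 7 through a closed six-membered chair transition state with magnesium bridging both oxygens (Zimmerman–Traxler), forming C5–C6. The closest known reaction type is the copper–carbene-catalysed enantioselective conjugate addition of Grignard reagents to 3-substituted cycloalkenones with aldol trapping of the magnesium enolate; no ring is closed, and two skeletal bonds and three stereocentres are formed. C1 is set by the chiral carbene on copper, which differentiates the two faces of the flat enone. C5 is set by the substituents on C1: the aldehyde should approach the enolate face opposite the long silylalkenyl group, so that the C6 arm ends up cis to the C1 methyl, the relation needed for the trans ring fusion. C6 is set relative to C5 by the enolate geometry: the ring locks the enolate as E, and with the aldehyde substituent equatorial in the chair the anti aldol results. The step needs 1,4- over 1,2-addition, secured by the soft copper-bound nucleophile, slow addition of 4 and the ether medium, and it needs a kinetic aldol, secured by running and quenching the second stage at −78 °C so that retro-aldol and dehydration do not set in.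

Step 7
Reactants: 10 (2S,3S)-2-[(1S)-1-hydroxy-2-(2-methyl-1,3-dioxolan-2-yl)ethyl]-3-methyl-3-[(E)-2-(trimethylsilyl)ethenyl]cyclopentan-1-one
Product: 11 (2S,3S)-2-[(1S)-1-(tert-butyldimethylsilyloxy)-2-(2-methyl-1,3-dioxolan-2-yl)ethyl]-3-methyl-3-[(E)-2-(trimethylsilyl)ethenyl]cyclopentan-1-one
Conditions: TBSOTf (1.2 equiv), 2,6-lutidine, CH2Cl2, −78 °C
Reagents that add atoms: tert-butyldimethylsilyl trifluoromethanesulfonate, CC(C)(C)[Si](C)(C)OS(=O)(=O)C(F)(F)F
Why: O-silylation of a hindered secondary alcohol with a silyl triflate and a non-nucleophilic base; at −78 °C neither retro-aldol, enol silylation of the ketone nor opening of the ketal should compete.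

Step 8
Reactants: 11 (2S,3S)-2-[(1S)-1-(tert-butyldimethylsilyloxy)-2-(2-methyl-1,3-dioxolan-2-yl)ethyl]-3-methyl-3-[(E)-2-(trimethylsilyl)ethenyl]cyclopentan-1-one
Product: 12 (1R,2S,3S)-2-[(1S)-1-(tert-butyldimethylsilyloxy)-2-(2-methyl-1,3-dioxolan-2-yl)ethyl]-3-methyl-1-(propan-2-yl)-3-[(E)-2-(trimethylsilyl)ethenyl]cyclopentan-1-ol
Conditions: i-PrMgCl, CeCl3 (anhydrous, pre-stirred), THF, −78 → 0 °C
Reagents that add atoms: isopropylmagnesium chloride, CC(C)[Mg]Cl
Why: 1,2-Addition of an organocerium reagent; its low basicity should suppress enolisation, β-elimination of the C6 silyloxy group and β-hydride reduction. Attack on the cyclopentanone anti to the bulky C5 side chain sets C4 with the hydroxyl cis to that chain.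

Step 9
Reactants: 12 (1R,2S,3S)-2-[(1S)-1-(tert-butyldimethylsilyloxy)-2-(2-methyl-1,3-dioxolan-2-yl)ethyl]-3-methyl-1-(propan-2-yl)-3-[(E)-2-(trimethylsilyl)ethenyl]cyclopentan-1-ol
Product: 13 (1R,2S,3S)-2-[(1S)-1-(tert-butyldimethylsilyloxy)-2-(2-methyl-1,3-dioxolan-2-yl)ethyl]-3-methyl-1-(propan-2-yl)-3-[trans-3-(trimethylsilyl)oxiran-2-yl]cyclopentan-1-ol (both facial epoxide diastereomers)
Conditions: mCPBA, NaHCO3, CH2Cl2, 0 °C
Reagents that add atoms: 3-chloroperoxybenzoic acid, OOC(=O)c1cccc(Cl)c1
Why: Peracid (Prilezhaev) epoxidation of the only alkene, stereospecific for the trans epoxide; the buffer protects the ketal. The two facial diastereomers need not be separated because C9 and C10 lose their configuration in step 10.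

Step 10
Reactants: 13 (1R,2S,3S)-2-[(1S)-1-(tert-butyldimethylsilyloxy)-2-(2-methyl-1,3-dioxolan-2-yl)ethyl]-3-methyl-1-(propan-2-yl)-3-[trans-3-(trimethylsilyl)oxiran-2-yl]cyclopentan-1-ol
Product: 15 2-[(1R,2S,3R)-2-[(1S)-1-(tert-butyldimethylsilyloxy)-3-oxobutyl]-3-hydroxy-1-methyl-3-(propan-2-yl)cyclopentyl]acetaldehyde, via dihydroxysilane 14 (not isolated)
Conditions: HClO4 (0.5 M aq.), THF, 0 °C → rt, short reaction time
Reagents that add atoms: water, O
Why: Acid-catalysed epoxysilane-to-carbonyl rearrangement: water opens the protonated epoxide at the silicon-bearing C9 to give 14, and Peterson-type loss of trimethylsilanol gives the enol of the C9 aldehyde, while the same medium hydrolyses the dioxolane to the C8 methyl ketone. The hindered secondary silyl ether and the tertiary alcohol should tolerate cold dilute acid. 15 may sit partly as the reversible hemiketal between the C4 hydroxyl and the C8 ketone and is used at once.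

Step 11
Reactants: 15 2-[(1R,2S,3R)-2-[(1S)-1-(tert-butyldimethylsilyloxy)-3-oxobutyl]-3-hydroxy-1-methyl-3-(propan-2-yl)cyclopentyl]acetaldehyde
Product: 16 (3R,3aS,4S,8aR)-4-(tert-butyldimethylsilyloxy)-6,8a-dimethyl-3-(propan-2-yl)-1,2,3,3a,4,5,8,8a-octahydroazulen-3-ol
Conditions: TiCl3(DME)1.5, Zn–Cu couple, DME, reflux; 15 added by syringe pump (high dilution)
Reagents that add atoms: none
Why: Intramolecular McMurry coupling: ketyl coupling of aldehyde and ketone on low-valent titanium and deoxygenation of the titanium pinacolate give the C8=C9 alkene and close ring B as a seven-membered ring. No stereocentre is formed; free hydroxyl and silyl ether groups are tolerated, and the aryl ester is not yet present.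

Step 12
Reactants: 17 vanillic acid
Product: 19 4-(tert-butyldimethylsilyloxy)-3-methoxybenzoic acid, via bis-silylated vanillic acid 18 (not isolated)
Conditions: TBSCl (2.2 equiv), imidazole, DMF, rt; then AcOH–THF–H2O, rt
Reagents that add atoms: tert-butyldimethylsilyl chloride, CC(C)(C)[Si](C)(C)Cl
Why: Silylation of phenol and acid, then selective hydrolysis of the much more labile silyl ester; the aryl silyl ether should survive dilute acetic acid.

Step 13
Reactants: 19 4-(tert-butyldimethylsilyloxy)-3-methoxybenzoic acid
Product: 20 4-(tert-butyldimethylsilyloxy)-3-methoxybenzoyl chloride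
Conditions: (COCl)2, DMF (cat.), CH2Cl2, 0 °C → rt; volatiles removed, used crude
Reagents that add atoms: oxalyl chloride, ClC(=O)C(=O)Cl
Why: Acid chloride formation through the chloroiminium (Vilsmeier-type) intermediate under anhydrous conditions, which an aryl silyl ether tolerates.

Step 14
Reactants: 16 (3R,3aS,4S,8aR)-4-(tert-butyldimethylsilyloxy)-6,8a-dimethyl-3-(propan-2-yl)-1,2,3,3a,4,5,8,8a-octahydroazulen-3-ol; 20 4-(tert-butyldimethylsilyloxy)-3-methoxybenzoyl chloride
Product: 22 (3R,3aS,4S,8aR)-4-(tert-butyldimethylsilyloxy)-6,8a-dimethyl-3-(propan-2-yl)-1,2,3,3a,4,5,8,8a-octahydroazulen-3-yl 4-(tert-butyldimethylsilyloxy)-3-methoxybenzoate, via lithium alkoxide 21 (not isolated)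
Conditions: n-BuLi (1.05 equiv), THF, −78 °C; then 20, −78 °C → rt
Reagents that add atoms: none
Why: Acylation of a preformed tertiary lithium alkoxide with an aroyl chloride, the standard answer to a tertiary alcohol too hindered for amine-catalysed acylation. O6 is silylated, so only O4 can react, and no stereocentre is touched.

Step 15
Reactants: 22 (3R,3aS,4S,8aR)-4-(tert-butyldimethylsilyloxy)-6,8a-dimethyl-3-(propan-2-yl)-1,2,3,3a,4,5,8,8a-octahydroazulen-3-yl 4-(tert-butyldimethylsilyloxy)-3-methoxybenzoate
Product: 23 (3R,3aS,4S,8aR)-4-hydroxy-6,8a-dimethyl-3-(propan-2-yl)-1,2,3,3a,4,5,8,8a-octahydroazulen-3-yl 4-hydroxy-3-methoxybenzoate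
Conditions: HF·pyridine, pyridine, THF, 0 °C → rt
Reagents that add atoms: none
Why: Fluoride cleavage of both Si–O bonds in a buffered, non-basic medium. No free C6 alkoxide is formed, so the acyl group should not migrate from O4 to O6, and the tertiary ester is not ionised.

Step 16
Reactants: 23 (3R,3aS,4S,8aR)-4-hydroxy-6,8a-dimethyl-3-(propan-2-yl)-1,2,3,3a,4,5,8,8a-octahydroazulen-3-yl 4-hydroxy-3-methoxybenzoate
Product: 24 (3R,3aS,4S,6R,7S,8aR)-6,7-epoxy-4-hydroxy-6,8a-dimethyl-3-(propan-2-yl)decahydroazulen-3-yl 4-hydroxy-3-methoxybenzoate (CNP0315707.1)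
Conditions: VO(acac)2 (5 mol %), t-BuOOH (1.5 equiv, in decane), CH2Cl2, 0 °C → rt
Reagents that add atoms: tert-butyl hydroperoxide, CC(C)(C)OO
Why: Hydroxyl-directed epoxidation of a homoallylic alcohol: the C6 alkoxide bound to the pentavalent vanadium alkylperoxide delivers oxygen to the alkene face on which the hydroxyl sits, which is also the face free of the angular methyl, and this sets C8 (R) and C9 (S). The phenol is deactivated by its para ester and should at most act as a spectator ligand; O4 is acylated, so it cannot open the epoxide.

## Compound list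

1 | ethynyltrimethylsilane | C#C[Si](C)(C)C | starting material
2 | (E)-tributyl[2-(trimethylsilyl)ethenyl]stannane | CCCC[Sn](CCCC)(CCCC)/C=C/[Si](C)(C)C | intermediate
3 | (E)-(2-bromoethenyl)trimethylsilane | C[Si](C)(C)/C=C/Br | intermediate
4 | (E)-[2-(trimethylsilyl)ethenyl]magnesium bromide | C[Si](C)(C)/C=C/[Mg]Br | intermediate
5 | ethyl acetoacetate | CCOC(=O)CC(C)=O | starting material
6 | ethyl (2-methyl-1,3-dioxolan-2-yl)acetate | CCOC(=O)CC1(C)OCCO1 | intermediate
7 | (2-methyl-1,3-dioxolan-2-yl)acetaldehyde | CC1(CC=O)OCCO1 | intermediate
8 | 3-methylcyclopent-2-en-1-one | CC1=CC(=O)CC1 | starting material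
9 | bromomagnesium (S)-3-methyl-3-[(E)-2-(trimethylsilyl)ethenyl]cyclopent-1-en-1-olate (not isolated) | C[C@]1(/C=C/[Si](C)(C)C)CCC(O[Mg]Br)=C1 | intermediate
10 | (2S,3S)-2-[(1S)-1-hydroxy-2-(2-methyl-1,3-dioxolan-2-yl)ethyl]-3-methyl-3-[(E)-2-(trimethylsilyl)ethenyl]cyclopentan-1-one | O=C1CC[C@](C)(/C=C/[Si](C)(C)C)[C@H]1[C@@H](O)CC1(C)OCCO1 | intermediate
11 | (2S,3S)-2-[(1S)-1-(tert-butyldimethylsilyloxy)-2-(2-methyl-1,3-dioxolan-2-yl)ethyl]-3-methyl-3-[(E)-2-(trimethylsilyl)ethenyl]cyclopentan-1-one | O=C1CC[C@](C)(/C=C/[Si](C)(C)C)[C@H]1[C@@H](O[Si](C)(C)C(C)(C)C)CC1(C)OCCO1 | intermediate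
12 | (1R,2S,3S)-2-[(1S)-1-(tert-butyldimethylsilyloxy)-2-(2-methyl-1,3-dioxolan-2-yl)ethyl]-3-methyl-1-(propan-2-yl)-3-[(E)-2-(trimethylsilyl)ethenyl]cyclopentan-1-ol | O[C@@]1(C(C)C)CC[C@](C)(/C=C/[Si](C)(C)C)[C@H]1[C@@H](O[Si](C)(C)C(C)(C)C)CC1(C)OCCO1 | intermediate
13 | (1R,2S,3S)-2-[(1S)-1-(tert-butyldimethylsilyloxy)-2-(2-methyl-1,3-dioxolan-2-yl)ethyl]-3-methyl-1-(propan-2-yl)-3-[trans-3-(trimethylsilyl)oxiran-2-yl]cyclopentan-1-ol (trans epoxide, both facial diastereomers, epoxide centres left open in the SMILES) | O[C@@]1(C(C)C)CC[C@](C)(C2OC2[Si](C)(C)C)[C@H]1[C@@H](O[Si](C)(C)C(C)(C)C)CC1(C)OCCO1 | intermediate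
14 | (1R,2S,3S)-2-[(1S)-1-(tert-butyldimethylsilyloxy)-2-(2-methyl-1,3-dioxolan-2-yl)ethyl]-3-[1,2-dihydroxy-2-(trimethylsilyl)ethyl]-3-methyl-1-(propan-2-yl)cyclopentan-1-ol (not isolated, diol centres as formed from 13) | O[C@@]1(C(C)C)CC[C@](C)(C(O)C(O)[Si](C)(C)C)[C@H]1[C@@H](O[Si](C)(C)C(C)(C)C)CC1(C)OCCO1 | intermediate
15 | 2-[(1R,2S,3R)-2-[(1S)-1-(tert-butyldimethylsilyloxy)-3-oxobutyl]-3-hydroxy-1-methyl-3-(propan-2-yl)cyclopentyl]acetaldehyde | O[C@@]1(C(C)C)CC[C@](C)(CC=O)[C@H]1[C@@H](O[Si](C)(C)C(C)(C)C)CC(C)=O | intermediate
16 | (3R,3aS,4S,8aR)-4-(tert-butyldimethylsilyloxy)-6,8a-dimethyl-3-(propan-2-yl)-1,2,3,3a,4,5,8,8a-octahydroazulen-3-ol | O[C@@]1(C(C)C)CC[C@]2(C)CC=C(C)C[C@H](O[Si](C)(C)C(C)(C)C)[C@H]21 | intermediate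
17 | vanillic acid (4-hydroxy-3-methoxybenzoic acid) | COc1cc(C(=O)O)ccc1O | starting material
18 | tert-butyldimethylsilyl 4-(tert-butyldimethylsilyloxy)-3-methoxybenzoate (not isolated) | COc1cc(C(=O)O[Si](C)(C)C(C)(C)C)ccc1O[Si](C)(C)C(C)(C)C | intermediate
19 | 4-(tert-butyldimethylsilyloxy)-3-methoxybenzoic acid | COc1cc(C(=O)O)ccc1O[Si](C)(C)C(C)(C)C | intermediate
20 | 4-(tert-butyldimethylsilyloxy)-3-methoxybenzoyl chloride | COc1cc(C(=O)Cl)ccc1O[Si](C)(C)C(C)(C)C | intermediate
21 | lithium (3R,3aS,4S,8aR)-4-(tert-butyldimethylsilyloxy)-6,8a-dimethyl-3-(propan-2-yl)-1,2,3,3a,4,5,8,8a-octahydroazulen-3-olate (not isolated) | [Li+].[O-][C@@]1(C(C)C)CC[C@]2(C)CC=C(C)C[C@H](O[Si](C)(C)C(C)(C)C)[C@H]21 | intermediate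
22 | (3R,3aS,4S,8aR)-4-(tert-butyldimethylsilyloxy)-6,8a-dimethyl-3-(propan-2-yl)-1,2,3,3a,4,5,8,8a-octahydroazulen-3-yl 4-(tert-butyldimethylsilyloxy)-3-methoxybenzoate | COc1cc(C(=O)O[C@@]2(C(C)C)CC[C@]3(C)CC=C(C)C[C@H](O[Si](C)(C)C(C)(C)C)[C@H]32)ccc1O[Si](C)(C)C(C)(C)C | intermediate
23 | (3R,3aS,4S,8aR)-4-hydroxy-6,8a-dimethyl-3-(propan-2-yl)-1,2,3,3a,4,5,8,8a-octahydroazulen-3-yl 4-hydroxy-3-methoxybenzoate | COc1cc(C(=O)O[C@@]2(C(C)C)CC[C@]3(C)CC=C(C)C[C@H](O)[C@H]32)ccc1O | intermediate
24 | (3R,3aS,4S,6R,7S,8aR)-6,7-epoxy-4-hydroxy-6,8a-dimethyl-3-(propan-2-yl)decahydroazulen-3-yl 4-hydroxy-3-methoxybenzoate (CNP0315707.1) | COc1cc(C(=O)O[C@@]2(C(C)C)CC[C@]3(C)C[C@@H]4O[C@]4(C)C[C@H](O)[C@H]32)ccc1O | target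

## Step count and least certain steps

Total: 16 steps. Longest linear sequence: 12 steps (1, 2, 3, 6, 7, 8, 9, 10, 11, 14, 15, 16); the aldehyde branch (4, 5) and the acyl donor branch (12, 13) join at steps 6 and 14.

**Step 6 (key step).** Three things can go wrong.
- Enantioselection and 1,4-selectivity may be poor, because five-membered enones are flat and slow in conjugate additions and an alkenyl Grignard reagent is more prone to direct carbonyl attack than an alkyl one.
- Facial selection at C5 may be poor, because methyl and alkenyl on C1 differ little in size next to the enolate carbon.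
- The anti preference at C6 may be weak, because chair transition states of cyclic E-enolates are only moderately biased.

The fallback separates the two bond formations. It sets out from 8: bromide 3 is converted (t-BuLi, then i-Bu2AlCl) into diisobutyl[(E)-2-(trimethylsilyl)ethenyl]aluminium F1. F1 is added to 8 under Cu(OTf)2 and a chiral sulfonate-bearing imidazolinium salt, a catalyst class suited to alkenylaluminium additions to β-substituted cyclopentenones. The aluminium enolate is trapped with Me3SiOTf as the silyl enol ether F2, which can be purified and checked for enantiomeric purity. MeLi then cleaves F2 to the lithium enolate F3, if needed with the metal exchanged for a dialkylboron to tighten the chair, and addition of 7 at −78 °C comes back to the route at 10.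

**Step 14.** Acylation of the very hindered alkoxide may be incomplete. The C6 silyl group may also shift to the C4 alkoxide through a six-membered transition state, after which the acyl group would end up on O6. The fallback activates the acyl donor instead of the alcohol: acid 19 is dehydrated with DCC to 4-(tert-butyldimethylsilyloxy)-3-methoxybenzoic anhydride F4. Then 16 is treated with F4, MgBr2·OEt2 and a hindered tertiary amine in CH2Cl2 at rt (dual activation without a free alkoxide), which comes back at 22.

**Step 11.** The keto-aldehyde may undergo intramolecular aldol reaction on the Lewis-acidic titanium, since both six-membered modes are open. The ketone may be held as the hemiketal with the C4 hydroxyl and dehydrate to an enol ether, or intermolecular coupling may compete. The fallback replaces carbonyl coupling by olefin metathesis: from 15, double Wittig methylenation (Ph3PCH3Br, KOt-Bu, THF, 0 °C) gives the diene (1R,2S,3R)-2-[(1S)-1-(tert-butyldimethylsilyloxy)-3-methylbut-3-en-1-yl]-3-methyl-1-(propan-2-yl)-3-(prop-2-en-1-yl)cyclopentan-1-ol F5. Ring-closing metathesis with second-generation Grubbs catalyst (toluene, 80 °C) forms the same C8=C9 bond and comes back at 16.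

**Step 8.** The hindered ketone may enolise with loss of the C6 silyloxy group, may be reduced by β-hydride transfer from the secondary alkyl metal, or may be attacked from the wrong face. The fallback uses a smaller sp2 nucleophile that cannot transfer hydride: from 11, isopropenylmagnesium bromide and CeCl3 (THF, −78 °C) give the isopropenyl carbinol (1S,2S,3S)-2-[(1S)-1-(tert-butyldimethylsilyloxy)-2-(2-methyl-1,3-dioxolan-2-yl)ethyl]-3-methyl-1-(prop-1-en-2-yl)-3-[(E)-2-(trimethylsilyl)ethenyl]cyclopentan-1-ol F6. Hydroxyl-directed hydrogenation (H2, [Ir(cod)(PCy3)(py)]PF6, CH2Cl2) reduces only the alkene next to the tertiary hydroxyl, leaves the remote vinylsilane, and comes back at 12.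

**Step 16.** The free phenol may bind to vanadium and slow the directed oxygen transfer or be degraded oxidatively, and the epoxide may open on long exposure to the Lewis acid. The fallback masks the phenol through the oxidation. From 23, selective acetylation of the phenol (Ac2O, Et3N, CH2Cl2, 0 °C; the hindered secondary alcohol is much slower) gives the aryl acetate (3R,3aS,4S,8aR)-4-hydroxy-6,8a-dimethyl-3-(propan-2-yl)-1,2,3,3a,4,5,8,8a-octahydroazulen-3-yl 4-acetoxy-3-methoxybenzoate F7. The same directed epoxidation gives the epoxy acetate (3R,3aS,4S,6R,7S,8aR)-6,7-epoxy-4-hydroxy-6,8a-dimethyl-3-(propan-2-yl)decahydroazulen-3-yl 4-acetoxy-3-methoxybenzoate F8. Brief aminolysis of the aryl acetate with pyrrolidine (CH2Cl2, 0 °C) comes back at 24.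

## Further compounds

F1 | step 6 | diisobutyl[(E)-2-(trimethylsilyl)ethenyl]aluminium | CC(C)C[Al](CC(C)C)/C=C/[Si](C)(C)C
F2 | step 6 | (S)-trimethyl({3-methyl-3-[(E)-2-(trimethylsilyl)ethenyl]cyclopent-1-en-1-yl}oxy)silane | C[C@]1(/C=C/[Si](C)(C)C)CCC(O[Si](C)(C)C)=C1
F3 | step 6 | lithium (S)-3-methyl-3-[(E)-2-(trimethylsilyl)ethenyl]cyclopent-1-en-1-olate | C[C@]1(/C=C/[Si](C)(C)C)CCC(O[Li])=C1
F4 | step 14 | 4-(tert-butyldimethylsilyloxy)-3-methoxybenzoic anhydride | COc1cc(C(=O)OC(=O)c2ccc(O[Si](C)(C)C(C)(C)C)c(OC)c2)ccc1O[Si](C)(C)C(C)(C)C
F5 | step 11 | (1R,2S,3R)-2-[(1S)-1-(tert-butyldimethylsilyloxy)-3-methylbut-3-en-1-yl]-3-methyl-1-(propan-2-yl)-3-(prop-2-en-1-yl)cyclopentan-1-ol | O[C@@]1(C(C)C)CC[C@](C)(CC=C)[C@H]1[C@@H](O[Si](C)(C)C(C)(C)C)CC(C)=C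
F6 | step 8 | (1S,2S,3S)-2-[(1S)-1-(tert-butyldimethylsilyloxy)-2-(2-methyl-1,3-dioxolan-2-yl)ethyl]-3-methyl-1-(prop-1-en-2-yl)-3-[(E)-2-(trimethylsilyl)ethenyl]cyclopentan-1-ol | O[C@@]1(C(C)=C)CC[C@](C)(/C=C/[Si](C)(C)C)[C@H]1[C@@H](O[Si](C)(C)C(C)(C)C)CC1(C)OCCO1
F7 | step 16 | (3R,3aS,4S,8aR)-4-hydroxy-6,8a-dimethyl-3-(propan-2-yl)-1,2,3,3a,4,5,8,8a-octahydroazulen-3-yl 4-acetoxy-3-methoxybenzoate | COc1cc(C(=O)O[C@@]2(C(C)C)CC[C@]3(C)CC=C(C)C[C@H](O)[C@H]32)ccc1OC(C)=O
F8 | step 16 | (3R,3aS,4S,6R,7S,8aR)-6,7-epoxy-4-hydroxy-6,8a-dimethyl-3-(propan-2-yl)decahydroazulen-3-yl 4-acetoxy-3-methoxybenzoate | COc1cc(C(=O)O[C@@]2(C(C)C)CC[C@]3(C)C[C@@H]4O[C@]4(C)C[C@H](O)[C@H]32)ccc1OC(C)=O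
A1 | alternative 1 | cis-divinylcyclopropane: 1-(trimethylsilyloxy)-2-methyl-2-vinylcyclopropane carrying on C1, cis to the vinyl group, the (R)-2-methyl-5-(propan-2-yl)-5-(triethylsilyloxy)cyclopent-1-en-1-yl group | C=C[C@@]1(C)C[C@@]1(O[Si](C)(C)C)C1=C(C)CC[C@@]1(O[Si](CC)(CC)CC)C(C)C
A2 | alternative 1 | bicyclic C6 trimethylsilyl enol ether with the C8=C9 alkene and the C4 triethylsilyl ether | CC[Si](CC)(CC)O[C@@]1(C(C)C)CC[C@]2(C)CC=C(C)CC(O[Si](C)(C)C)=C21
A3 | alternative 2 | acyclic C5 diazo ester with the C4 methoxymethyl ether and the allylic pivalate chain | COCO[C@@H](C(C)C)CC[C@](C)(C/C=C(/C)COC(=O)C(C)(C)C)C(=[N+]=[N-])C(=O)OC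
A4 | alternative 2 | ring A methyl ester with C1, C4 and C5 set | COCO[C@@]1(C(C)C)CC[C@](C)(C/C=C(/C)COC(=O)C(C)(C)C)[C@H]1C(=O)OC
A5 | alternative 3 | (S)-terpinen-4-ol | CC1=CC[C@](O)(C(C)C)CC1
A6 | alternative 3 | yne-vinylcyclopropane with the 1-(tert-butyldimethylsilyloxy)cyclopropyl group | C#C[C@](O)(C(C)C)CC/C(C)=C/C1(O[Si](C)(C)C(C)(C)C)CC1
A7 | alternative 3 | bicyclic dienyl silyl ether (C5=C6 and C9=C10, siloxy on C9) | O[C@@]1(C(C)C)CC[C@]2(C)C=C(O[Si](C)(C)C(C)(C)C)CCC=C21
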